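Look for slowness in the spring, autumn and midnight runs and read no steady drift past the first reading.

| flask | starting complex | incoming ligand | remark | time |
|---|---|---|---|---|
| spring | 0.050 M | 0.50 equiv | run made earlier |  |
| autumn | 0.050 M | 0.75 equiv | run made earlier |  |
| midnight | 0.10 M | 1 equiv | run made earlier |  |
| flask | 0.050 M | 1.00 equiv |  | 80 min |

| run | time / min | complex with two exchanged / % |
|---|---|---|
| spring | 4.00 | 3.0 |
| spring | 12.0 | 1.7 |
| spring | 25.0 | 2.6 |
| spring | 30.0 | 2.2 |
| spring | 50.0 | 2.4 |
| spring | 60.0 | 2.6 |
| spring | 80.0 | 1.2 |
| autumn | 4.00 | 5.7 |
| autumn | 12.0 | 3.8 |
| autumn | 25.0 | 2.9 |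
| autumn | 30.0 | 3.8 |
| autumn | 50.0 | 4.5 |
| autumn | 60.0 | 4.7 |
| autumn | 80.0 | 3.8 |
| midnight | 8.00 | 7.9 |
| midnight | 20.0 | 5.3 |
| midnight | 40.0 | 7.4 |
| midnight | 60.0 | 6.8 |
| midnight | 80.0 | 6.9 |

(standard deviation of a reading: 0.5 percentage points)



- equivalents of incoming ligand to starting complex, everything else as given, that leave most complex with two exchanged at 80 min
- the amount of complex with two exchanged then, in percent of the starting complex charged
- the amount of complex with two exchanged with the amounts as given

Count turnovers instead. Each exchange takes one incoming ligand, so assume that a stopped flask has used its ligand. Its exchanges per starting complex then equal the equivalents charged; call this the turnover count 1.00 for the flask.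

My reckoning: the midnight run has the same count at twice the concentration, so take its mean from 20.0 min on, 6.60% of the charge, for the flask. Expect the complex with two exchanged to peak near a count of 2.

The forecast says 6.8% for the flask, and an optimum of 30% at 5 equiv, holding that the yield “keeps rising with excess ligand until a third exchange” consumes the product. On the optimum, my count parts from it.

The flask gives 6.79%; the best recipe gives 16.4% at 2.30 equiv, less than the forecast's equivalents.

    starting complex + incoming ligand → leaving ligand + complex with one exchanged (k = 0.170 /M/s)
    complex with one exchanged + incoming ligand → leaving ligand + complex with two exchanged (k = 0.140 /M/s)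
    complex with two exchanged + incoming ligand → leaving ligand + complex with three exchanged (k = 0.0610 /M/s)
    complex with three exchanged + incoming ligand → leaving ligand + complex with four exchanged (k = 0.120 /M/s)
    complex with two exchanged ⇌ isomer of the product (K = 2.80, k = 0.00640 /s)

At 80.0 min the flask holds 0% of its incoming ligand against 31% of its starting complex, so incoming ligand is the limiting reagent. Weight the forms in the flask by their exchanges, the isomer of the product counting as two: the sum is 1.00, against the count 1.00. Now take a second flask, charged from the start with 4.00 equiv and otherwise the same, and read it at 80.0 min: 6.15% of its ligand remains, so its count reaches 3.75, and in it the complex with four exchanged holds 86.9% of the charge while the complex with two exchanged holds 2.83%.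

(The readings are calculated from invented constants; scatter was added.)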